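The cedar run, made earlier with the same charges of substrate and reagent as larch but less capture agent, shows trapped intermediate readings between 2.6% and 5.6% while target climbs to a highest reading of 36.1%. Larch is the flask we are asked about, followed so far for its first hours.

| setting | larch | cedar | flask |
|---|---|---|---|
| substrate | 20 mM | 20 mM | 20 mM |
| reagent | 80 mM | 80 mM | 80.0 mM |
| capture agent | 1 mM | 0.67 mM | 1.00 mM |
| remark | the very flask that is asked about, followed so far | run made earlier |  |
| time |  |  | 3.0 d |

larch run (percent of the substrate charged)

| time / h | trapped intermediate / % | target / % |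
|---|---|---|
| 1.00 | 2.8 | 0 |
| 2.00 | 4.4 | 2.8 |
| 2.50 | 3.2 | 3.3 |
| 4.00 | 5.7 | 5.3 |
| 6.00 | 4.6 | 8.8 |
| 10.0 | 4.3 | 16.6 |
| 15.0 | 4.8 | 22.1 |

cedar run (percent of the substrate charged)

| time / d | trapped intermediate / % | target / % |
|---|---|---|
| 0.167 | 5.6 | 5.7 |
| 0.500 | 2.8 | 17.5 |
| 0.833 | 3.8 | 26.6 |
| 1.25 | 3.5 | 31.8 |
| 1.67 | 3.9 | 34.9 |
| 2.50 | 2.6 | 36.1 |
| 3.00 | 3.5 | 34.0 |

(scatter of a reading: 1 percentage point)

1. share of trapped intermediate in trapped intermediate plus target at 50 min
2. share of trapped intermediate in trapped intermediate plus target at 3.0 d

We read the trapped column first. Larch's 5.00% is what we call the trap ceiling: capture agent charged over substrate charged, in percent. Cedar's ceiling is 3.35%. The last four readings average 4.85% in larch and 3.38% in cedar, each close to its ceiling given a scatter of 1 percentage point, so we take the capture agent as the limiting reagent of the trapping.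

Next comes the target column. At about 4.00 h cedar reads 5.7% and larch 5.3%, alike within the scatter, so we expect larch to flatten where cedar does; the mean of cedar's last three target readings, our plateau, is 35.0%. Ceiling over ceiling plus plateau gives an end share of 12.5%.

At 50 min larch is still filling its trap. Scaling the 2.8% read at 1.00 h in proportion to time gives 2.33%. Target starts with a lag, and a rate growing in proportion to time integrates to an amount growing as time squared, so the 2.8% at 2.00 h shrinks to 0.486%. Our early share is a rough 82.8%.

The forecast, which parts from our early figure, gives 88% and 12%, reasoning that “the agent is a small stoichiometric sink”.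

The flask gives 82.7% at 50 min and 12.6% at 3.0 d.

    substrate + reagent → intermediate A (k = 1.42 M⁻¹ min⁻¹)
    reagent + intermediate A → intermediate B (k = 0.201 M⁻¹ min⁻¹)
    intermediate B → target (k = 0.00138 min⁻¹)
    2 reagent → self-condensation product (k = 0.449 M⁻¹ min⁻¹)
    capture agent + intermediate A → trapped intermediate (k = 1.22 M⁻¹ min⁻¹)

At 3.00 d the flask holds 5.00% trapped intermediate, level with its ceiling of 5.00%, and 0% of its capture agent remains. A neighbour flask charged with 0.25 mM of capture agent has a ceiling of 1.25%, which beside our plateau reckons to a share of 3.45%; at 3.0 d that neighbour flask gives 3.44%.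

The data were generated by integration with constants of no real substance; the scatter is artificial.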